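The side-chain carbons are counted C1′ outward from quinone ring A. The route rests on cutting C7′–C8′, the bond between the only stereocentre and the homoallylic CH2 of the hexaprenyl tail. The key step is a copper-catalysed, stereoinvertive sp3–sp3 cross-coupling. In it, the C31 homohexaprenyl Grignard reagent displaces the (S)-C7′ tosylate of a C22 fragment whose ring A is masked as its 1,4-dimethyl ether. One operation completes the C51 skeleton and sets (R)-C7′, leaving only the oxidative unmasking of ring A. It exploits that C7′ is a secondary carbon flanked only by CH3 and unbranched C6′H2, three methylenes from C3′=C2′. Inversion should therefore outrun elimination and ionisation. The chirality is bought as (S)-propylene oxide.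

Key step: step 14

Remark: C14 of sulfone 11 is a transient stereocentre carried as a mixture, because step 7 turns it into CH2. Compounds 1, 15 and 19 are taken as catalogue compounds of the stated isomeric purity.

Step 1
Reactants: 1 (2E,6E)-farnesyl bromide; 2 bis(pinacolatoboryl)methane
Product: 4 (3E,7E)-homofarnesol, via homofarnesyl pinacol boronate 3 (not isolated)
Conditions: NaOtBu, THF, 0 °C → rt; then NaOH, H2O2, 0 °C
Reagents that add atoms: hydrogen peroxide OO
Why: Alkoxide-triggered deborylative alkylation of the geminal diboronate gives an α-boryl carbanion that displaces the primary allylic bromide in SN2 fashion with the alkene geometry untouched, and boronate oxidation then gives the one-carbon homologated alcohol.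

Step 2
Reactants: 4 (3E,7E)-homofarnesol
Product: 5 (3E,7E)-homofarnesyl pivalate
Conditions: PivCl, pyridine, DMAP (cat.), CH2Cl2, 0 °C → rt
Reagents that add atoms: pivaloyl chloride CC(C)(C)C(=O)Cl
Why: DMAP-catalysed acylation installs a hindered ester that should resist the sulfonyl carbanion of step 6 and still fall to hydride in step 7.

Step 3
Reactants: 5 (3E,7E)-homofarnesyl pivalate
Product: 6 (3E,7E,11E)-13-hydroxy-4,8,12-trimethyltrideca-3,7,11-trien-1-yl pivalate
Conditions: SeO2 (0.1 equiv), salicylic acid (0.1 equiv), t-BuOOH (70 % aq.), CH2Cl2, 0 °C → rt, stopped at partial conversion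
Reagents that add atoms: tert-butyl hydroperoxide CC(C)(C)OO
Why: The catalytic SeO2 allylic oxidation (Riley oxidation, ene reaction then [2,3]-sigmatropic shift) should prefer the most accessible terminal isopropylidene group and oxidise the methyl group trans to the chain, which gives the 11E allylic alcohol.

Step 4
Reactants: 6 (3E,7E,11E)-13-hydroxy-4,8,12-trimethyltrideca-3,7,11-trien-1-yl pivalate
Product: 7 (3E,7E,11E)-13-bromo-4,8,12-trimethyltrideca-3,7,11-trien-1-yl pivalate
Conditions: CBr4, PPh3, CH2Cl2, 0 °C
Reagents that add atoms: carbon tetrabromide BrC(Br)(Br)Br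
Why: The Appel reaction converts the primary allylic alcohol into the bromide by SN2 displacement of the alkoxyphosphonium ion, at low temperature without allylic transposition.

Step 5
Reactants: 1 (2E,6E)-farnesyl bromide; 8 sodium benzenesulfinate
Product: 9 (2E,6E)-farnesyl phenyl sulfone
Conditions: DMF, rt
Reagents that add atoms: none
Why: S-alkylation of the ambident sulfinate by the soft primary allylic bromide (SN2) gives the allylic sulfone with both alkene geometries retained.

Step 6
Reactants: 9 (2E,6E)-farnesyl phenyl sulfone; 7 (3E,7E,11E)-13-bromo-4,8,12-trimethyltrideca-3,7,11-trien-1-yl pivalate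
Product: 11 (3E,7E,11E,15E,19E)-4,8,12,16,20,24-hexamethyl-14-(phenylsulfonyl)pentacosa-3,7,11,15,19,23-hexaen-1-yl pivalate, via lithiated sulfone 10 (not isolated)
Conditions: n-BuLi (1.0 equiv), THF/DMPU, −78 °C; then 7, −78 °C
Reagents that add atoms: none
Why: Alkylation of the sulfone-stabilised allyl anion (Biellmann/Julia-type polyprenyl coupling) takes place at the α-carbon with the highly reactive allylic bromide, and the hindered pivalate should be left alone at −78 °C.

Step 7
Reactants: 11 (3E,7E,11E,15E,19E)-4,8,12,16,20,24-hexamethyl-14-(phenylsulfonyl)pentacosa-3,7,11,15,19,23-hexaen-1-yl pivalate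
Product: 12 all-E-homohexaprenol, (3E,7E,11E,15E,19E)-4,8,12,16,20,24-hexamethylpentacosa-3,7,11,15,19,23-hexaen-1-ol
Conditions: PdCl2(dppp) (5 mol %), LiEt3BH (5 equiv), THF, 0 °C → rt
Reagents that add atoms: none
Why: Palladium-catalysed reductive desulfonylation runs through a π-allylpalladium hydride that delivers hydrogen to the less substituted terminus with the alkene position and E geometry retained, and the excess LiEt3BH cleaves the non-allylic pivalate in the same pot.

Step 8
Reactants: 12 all-E-homohexaprenol
Product: 13 all-E-homohexaprenyl bromide, (3E,7E,11E,15E,19E)-1-bromo-4,8,12,16,20,24-hexamethylpentacosa-3,7,11,15,19,23-hexaene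
Conditions: CBr4, PPh3, CH2Cl2, 0 °C
Reagents that add atoms: carbon tetrabromide BrC(Br)(Br)Br
Why: The Appel reaction turns the primary homoallylic alcohol into the bromide under neutral conditions that leave the six acid-sensitive trisubstituted alkenes alone.

Step 9
Reactants: 14 4-bromo-1-(trimethylsilyl)but-1-yne; 15 (S)-propylene oxide
Product: 17 (S)-7-(trimethylsilyl)hept-6-yn-2-ol, via butynyl Grignard reagent 16 (not isolated)
Conditions: Mg, THF; then CuI (10 mol %), 15, −30 → 0 °C; aqueous work-up
Reagents that add atoms: none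
Why: Copper-catalysed epoxide opening by the Grignard reagent occurs at the unsubstituted CH2 (SN2), so the C–O stereocentre of (S)-propylene oxide passes unchanged into the (S)-carbinol.

Step 10
Reactants: 17 (S)-7-(trimethylsilyl)hept-6-yn-2-ol
Product: 18 (S)-hept-6-yn-2-ol
Conditions: K2CO3 (cat.), MeOH, rt
Reagents that add atoms: none
Why: Base-catalysed methanolysis of the alkynyl C–Si bond (protiodesilylation) frees the terminal alkyne without touching the carbinol centre.

Step 11
Reactants: 19 1,4-dimethoxy-2-methylnaphthalene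
Product: 20 2-(chloromethyl)-1,4-dimethoxy-3-methylnaphthalene
Conditions: (CH2O)n, conc. aq. HCl, AcOH, rt → 40 °C
Reagents that add atoms: formaldehyde C=O; hydrogen chloride Cl
Why: The Blanc chloromethylation is an electrophilic aromatic substitution that can only strike C3, the single free position of the doubly methoxy-activated ring A.

Step 12
Reactants: 18 (S)-hept-6-yn-2-ol; 20 2-(chloromethyl)-1,4-dimethoxy-3-methylnaphthalene
Product: 22 (2S,6E)-8-(1,4-dimethoxy-3-methylnaphthalen-2-yl)-6-methyloct-6-en-2-ol, via alkenylalane 21 (not isolated)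
Conditions: Me3Al (3 equiv), Cp2ZrCl2 (0.25 equiv), ClCH2CH2Cl, 0 °C → rt; volatiles removed; then 20, NiCl2(PPh3)2 (5 mol %) pre-reduced with n-BuLi (10 mol %) to zerovalent nickel, THF, rt; aqueous work-up
Reagents that add atoms: trimethylaluminium C[Al](C)C
Why: Zirconium-catalysed Negishi carboalumination adds methyl and aluminium syn across the alkyne with aluminium at the terminus, and nickel-catalysed cross-coupling of the (E)-alkenylalane with the benzylic chloride proceeds with retention to fix the C2′=C3′ E alkene, while the alcohol is carried as its aluminium alkoxide.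

Step 13
Reactants: 22 (2S,6E)-8-(1,4-dimethoxy-3-methylnaphthalen-2-yl)-6-methyloct-6-en-2-ol
Product: 23 (2S,6E)-8-(1,4-dimethoxy-3-methylnaphthalen-2-yl)-6-methyloct-6-en-2-yl 4-methylbenzenesulfonate
Conditions: TsCl, Et3N, DMAP (cat.), CH2Cl2, 0 °C → rt
Reagents that add atoms: 4-toluenesulfonyl chloride Cc1ccc(cc1)S(=O)(=O)Cl
Why: Sulfonylation takes place at oxygen, so the (S) configuration at C7′ is retained while the hydroxyl group becomes a leaving group.

Step 14
Reactants: 13 all-E-homohexaprenyl bromide; 23 (2S,6E)-8-(1,4-dimethoxy-3-methylnaphthalen-2-yl)-6-methyloct-6-en-2-yl 4-methylbenzenesulfonate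
Product: 25 2-[(2E,7R,10E,14E,18E,22E,26E)-3,7,11,15,19,23,27,31-octamethyldotriaconta-2,10,14,18,22,26,30-heptaen-1-yl]-1,4-dimethoxy-3-methylnaphthalene, via homohexaprenylmagnesium bromide 24 (not isolated)
Conditions: 13 (1.5 equiv), Mg (I2-activated), THF, 40 °C; then added to 23, CuI (10 mol %), TMEDA (20 mol %), LiOMe (1 equiv), THF, 0 °C
Reagents that add atoms: none
Why: Grignard reagent 24 transmetalates to CuI to give a TMEDA/LiOMe-stabilised alkylcuprate, which attacks C7′ of 23 from the face opposite the C–O bond (SN2-type oxidative addition to a trivalent copper intermediate) and then reductively eliminates with retention, forming C7′–C8′. The closest known reaction type is the copper-catalysed Kumada-type cross-coupling of unactivated secondary alkyl tosylates with alkyl Grignard reagents, which is established to run with inversion. No ring is closed. The only new stereocentre, C7′, is controlled by substrate stereospecificity: the (S)-carbinol carbon derived from (S)-propylene oxide is inverted, and because C8′ takes the top CIP rank that oxygen held, the product is (R). The step needs substitution to beat E2 elimination and radical racemisation; the sulfonate (not halide) leaving group disfavours single-electron pathways, and C7′ carries only CH3 and an unbranched CH2, the least hindered secondary pattern. The aryl methyl ethers and the seven trisubstituted alkenes are inert, C7′ is too remote from C3′=C2′ for allylic ionisation, and the homoallylic Grignard carbon C8′ has no stereochemistry to lose.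

Step 15
Reactants: 25 2-[(2E,7R,10E,14E,18E,22E,26E)-3,7,11,15,19,23,27,31-octamethyldotriaconta-2,10,14,18,22,26,30-heptaen-1-yl]-1,4-dimethoxy-3-methylnaphthalene
Product: 26 2-methyl-3-[(2E,7R,10E,14E,18E,22E,26E)-3,7,11,15,19,23,27,31-octamethyldotriaconta-2,10,14,18,22,26,30-heptaen-1-yl]naphthalene-1,4-dione (target)
Conditions: (NH4)2Ce(NO3)6 (2.5 equiv), MeCN/CH2Cl2/H2O, 0 °C
Reagents that add atoms: water O
Why: Oxidative demethylation of the 1,4-dimethoxynaphthalene by tetravalent cerium, through the arene radical cation and addition of water, should give the quinone of ring A faster than the isolated trisubstituted alkenes are attacked, and the remote C7′ centre is untouched.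

Compound list
1 | (2E,6E)-farnesyl bromide | CC(C)=CCC/C(C)=C/CC/C(C)=C/CBr | starting material
2 | bis(pinacolatoboryl)methane | CC1(C)OB(CB2OC(C)(C)C(C)(C)O2)OC1(C)C | starting material
3 | (3E,7E)-homofarnesyl pinacol boronate | CC(C)=CCC/C(C)=C/CC/C(C)=C/CCB1OC(C)(C)C(C)(C)O1 | intermediate
4 | (3E,7E)-homofarnesol | CC(C)=CCC/C(C)=C/CC/C(C)=C/CCO | intermediate
5 | (3E,7E)-homofarnesyl pivalate | CC(C)=CCC/C(C)=C/CC/C(C)=C/CCOC(=O)C(C)(C)C | intermediate
6 | (3E,7E,11E)-13-hydroxy-4,8,12-trimethyltrideca-3,7,11-trien-1-yl pivalate | OC/C(C)=C/CC/C(C)=C/CC/C(C)=C/CCOC(=O)C(C)(C)C | intermediate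
7 | (3E,7E,11E)-13-bromo-4,8,12-trimethyltrideca-3,7,11-trien-1-yl pivalate | BrC/C(C)=C/CC/C(C)=C/CC/C(C)=C/CCOC(=O)C(C)(C)C | intermediate
8 | sodium benzenesulfinate | [Na+].[O-]S(=O)c1ccccc1 | starting material
9 | (2E,6E)-farnesyl phenyl sulfone | CC(C)=CCC/C(C)=C/CC/C(C)=C/CS(=O)(=O)c1ccccc1 | intermediate
10 | α-lithiated (2E,6E)-farnesyl phenyl sulfone | CC(C)=CCC/C(C)=C/CC/C(C)=C/C([Li])S(=O)(=O)c1ccccc1 | intermediate
11 | all-E C31 sulfone pivalate (mixture at C14) | CC(C)=CCC/C(C)=C/CC/C(C)=C/C(C/C(C)=C/CC/C(C)=C/CC/C(C)=C/CCOC(=O)C(C)(C)C)S(=O)(=O)c1ccccc1 | intermediate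
12 | all-E-homohexaprenol | CC(C)=CCC/C(C)=C/CC/C(C)=C/CC/C(C)=C/CC/C(C)=C/CC/C(C)=C/CCO | intermediate
13 | all-E-homohexaprenyl bromide | CC(C)=CCC/C(C)=C/CC/C(C)=C/CC/C(C)=C/CC/C(C)=C/CC/C(C)=C/CCBr | intermediate
14 | 4-bromo-1-(trimethylsilyl)but-1-yne | C[Si](C)(C)C#CCCBr | starting material
15 | (S)-propylene oxide | C[C@H]1CO1 | starting material
16 | 4-(trimethylsilyl)but-3-ynylmagnesium bromide | C[Si](C)(C)C#CCC[Mg]Br | intermediate
17 | (S)-7-(trimethylsilyl)hept-6-yn-2-ol | C[C@H](O)CCCC#C[Si](C)(C)C | intermediate
18 | (S)-hept-6-yn-2-ol | C[C@H](O)CCCC#C | intermediate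
19 | 1,4-dimethoxy-2-methylnaphthalene | COc1c(C)cc(OC)c2ccccc12 | starting material
20 | 2-(chloromethyl)-1,4-dimethoxy-3-methylnaphthalene | COc1c(C)c(CCl)c(OC)c2ccccc12 | intermediate
21 | (S,E)-alkenyldimethylalane carrying the O-dimethylaluminium alkoxide | C[C@H](O[Al](C)C)CCC/C(C)=C/[Al](C)C | intermediate
22 | (2S,6E)-8-(1,4-dimethoxy-3-methylnaphthalen-2-yl)-6-methyloct-6-en-2-ol | C[C@H](O)CCC/C(C)=C/Cc1c(C)c(OC)c2ccccc2c1OC | intermediate
23 | (2S,6E)-tosylate of 22 | C[C@H](OS(=O)(=O)c1ccc(C)cc1)CCC/C(C)=C/Cc1c(C)c(OC)c2ccccc2c1OC | intermediate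
24 | all-E-homohexaprenylmagnesium bromide | CC(C)=CCC/C(C)=C/CC/C(C)=C/CC/C(C)=C/CC/C(C)=C/CC/C(C)=C/CC[Mg]Br | intermediate
25 | (7′R)-hydroquinone dimethyl ether of the target | CC(C)=CCC/C(C)=C/CC/C(C)=C/CC/C(C)=C/CC/C(C)=C/CC/C(C)=C/CC[C@H](C)CCC/C(C)=C/Cc1c(C)c(OC)c2ccccc2c1OC | intermediate
26 | CNP0107344.1, (7′R)-configured naphthoquinone | CC(C)=CCC/C(C)=C/CC/C(C)=C/CC/C(C)=C/CC/C(C)=C/CC/C(C)=C/CC[C@H](C)CCC/C(C)=C/CC1=C(C)C(=O)c2ccccc2C1=O | target

Total step count: 15
Longest linear sequence: 9 steps (1, 2, 3, 4, 6, 7, 8, 14, 15)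

Steps most likely to fail

Step 14 (key step). E2 elimination of the secondary tosylate by the basic organometallic may compete with substitution, and so may erosion of the inversion through single-electron pathways. The fallback replaces the catalytic cross-coupling by alkylation of a stabilised carbanion that carries a removable activating group. It sets out from 13 and 23.
- 13 is treated with PhSO2Na in DMF to give all-E-homohexaprenyl phenyl sulfone F1.
- Its less basic lithio anion (n-BuLi, THF/DMPU, −78 °C → rt) should displace the tosylate of 23 with inversion, giving the C8′-phenylsulfonyl coupling product F2. It forms as a mixture at C8′, which is of no consequence.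
- Reductive desulfonylation (Na/Hg, Na2HPO4, MeOH/THF) removes the activating group and comes back to the route at 25.

Step 3. Competing oxidation at the two internal alkenes and over-oxidation of the allylic alcohol may leave little usable material. The fallback builds the E-allylic alcohol by cleavage and olefination instead of C–H oxidation. It sets out from 5.
- Terminal-selective bromohydrin formation (NBS, aq. THF, 0 °C) gives the terminal bromohydrin F3.
- K2CO3 in MeOH closes it to the terminal epoxide F4.
- H5IO6 (aq. THF) cleaves this to the C11 aldehyde F5.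
- E-selective Wittig olefination with the stabilised ylide Ph3P=C(CH3)CHO gives the (E)-enal F6.
- Luche reduction (NaBH4, CeCl3·7H2O, MeOH, 0 °C) spares the pivalate and comes back to the route at 6.

Step 12. Competing methyl transfer from aluminium, or deactivation of the nickel catalyst by the aluminium alkoxide and zirconium residues, may stall the coupling. The fallback reverses the polarity of the union. It sets out from 18 and 20.
- The carboalumination mixture from 18 is quenched with I2 to give (2S,6E)-7-iodo-6-methylhept-6-en-2-ol F7.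
- 20 is converted with Zn dust and LiCl in THF into the benzylic zinc chloride F8.
- A Negishi coupling of F7 with F8 (Pd(OAc)2, SPhos, THF, rt) proceeds with retention of the alkene geometry and comes back to the route at 22.

Further compounds
F1 | step 14 | all-E-homohexaprenyl phenyl sulfone | CC(C)=CCC/C(C)=C/CC/C(C)=C/CC/C(C)=C/CC/C(C)=C/CC/C(C)=C/CCS(=O)(=O)c1ccccc1
F2 | step 14 | C8′-phenylsulfonyl derivative of 25 (7′R, mixture at C8′) | CC(C)=CCC/C(C)=C/CC/C(C)=C/CC/C(C)=C/CC/C(C)=C/CC/C(C)=C/CC([C@H](C)CCC/C(C)=C/Cc1c(C)c(OC)c2ccccc2c1OC)S(=O)(=O)c1ccccc1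
F3 | step 3 | (3E,7E)-11-bromo-12-hydroxy-4,8,12-trimethyltrideca-3,7-dien-1-yl pivalate (racemic) | CC(C)(O)C(Br)CC/C(C)=C/CC/C(C)=C/CCOC(=O)C(C)(C)C
F4 | step 3 | (3E,7E)-11,12-epoxy-4,8,12-trimethyltrideca-3,7-dien-1-yl pivalate (racemic) | CC1(C)OC1CC/C(C)=C/CC/C(C)=C/CCOC(=O)C(C)(C)C
F5 | step 3 | (3E,7E)-4,8-dimethyl-11-oxoundeca-3,7-dien-1-yl pivalate | O=CCC/C(C)=C/CC/C(C)=C/CCOC(=O)C(C)(C)C
F6 | step 3 | (3E,7E,11E)-4,8,12-trimethyl-13-oxotrideca-3,7,11-trien-1-yl pivalate | O=C/C(C)=C/CC/C(C)=C/CC/C(C)=C/CCOC(=O)C(C)(C)C
F7 | step 12 | (2S,6E)-7-iodo-6-methylhept-6-en-2-ol | C[C@H](O)CCC/C(C)=C/I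
F8 | step 12 | (1,4-dimethoxy-3-methylnaphthalen-2-yl)methylzinc chloride | COc1c(C)c(C[Zn]Cl)c(OC)c2ccccc12
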